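**Assumption:** the target has no stereocentre and its 19-membered ring is conformationally mobile, so it is achiral and no stereocontrol is needed; compounds 1, 3, 6 and 9 are taken as catalogue chemicals.

**Ring labels:** ring A is the trioxygenated ring bonded through oxygen to the para-phenylene ring B; ring C is the trioxygenated ring bonded through oxygen to the meta-phenylene ring D.

## Retrosynthetic overview

1. Target 14 ⇐ tetramethyl ether 12 by global O-demethylation (last step).
2. 12 ⇐ open-chain bromo-phenol 11. The 19-membered macrocycle is the only ring made, closed by the aryl C–O bond between the ring D oxygen and ring C.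
3. 11 ⇐ styrene 8 + 3-iodophenol 9 (hydroboration/B-alkyl Suzuki makes the ring A–ring D bridge); 8 ⇐ aldehyde 7.
4. 7 ⇐ phenol 5 + 3-iodo-4,5-dimethoxybenzaldehyde 6 by intermolecular C–O coupling (ring B–O–ring A), iodide reacting in preference to bromide.
5. 5 ⇐ 3-bromo-4,5-dimethoxybenzaldehyde 1 + 4-iodophenol 3 (methylenation, then hydroboration/B-alkyl Suzuki); all four benzene rings are bought.

## Route

Step 1
Reactants: 1 3-bromo-4,5-dimethoxybenzaldehyde
Product: 2 1-bromo-5-ethenyl-2,3-dimethoxybenzene
Conditions: Ph3PCH3Br (1.3 equiv), KOtBu (1.3 equiv), THF, 0 °C to rt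
Reagents that add atoms: methyltriphenylphosphonium bromide, C[P+](c1ccccc1)(c1ccccc1)c1ccccc1.[Br-]
Why: Wittig methylenation of an aryl aldehyde with the non-stabilised ylide is dependable, and the aryl bromide and methyl ethers are inert to it.

Step 2
Reactants: 2 1-bromo-5-ethenyl-2,3-dimethoxybenzene; 3 4-iodophenol
Product: 5 4-[2-(3-bromo-4,5-dimethoxyphenyl)ethyl]phenol, via B-alkyl-9-BBN borane 4 (not isolated)
Conditions: 9-BBN (1.2 equiv), THF, 0 °C to rt; then 3 (1.2 equiv), PdCl2(dppf) (3 mol%), 3 M aq K3PO4, DMF, 50 °C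
Reagents that add atoms: none
Why: Anti-Markovnikov hydroboration of the styrene followed by B-alkyl Suzuki–Miyaura coupling gives the CH2CH2 bridge directly, because PdCl2(dppf) inserts into the C–I bond of 3 far faster than into the hindered, electron-rich ortho-methoxy C–Br bond.

Step 3
Reactants: 5 4-[2-(3-bromo-4,5-dimethoxyphenyl)ethyl]phenol; 6 3-iodo-4,5-dimethoxybenzaldehyde
Product: 7 3-{4-[2-(3-bromo-4,5-dimethoxyphenyl)ethyl]phenoxy}-4,5-dimethoxybenzaldehyde
Conditions: 6 (1.3 equiv), CuI (10 mol%), picolinic acid (20 mol%), K3PO4 (2 equiv), DMSO, 80 °C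
Reagents that add atoms: none
Why: Ullmann diaryl ether coupling in which monovalent copper activates the formyl-activated C–I bond of 6 at 80 °C while the unactivated ortho-methoxy C–Br bond of 5 stays intact, and 6 has no phenol so 5 is the only nucleophile.

Step 4
Reactants: 7 3-{4-[2-(3-bromo-4,5-dimethoxyphenyl)ethyl]phenoxy}-4,5-dimethoxybenzaldehyde
Product: 8 1-bromo-5-{2-[4-(5-ethenyl-2,3-dimethoxyphenoxy)phenyl]ethyl}-2,3-dimethoxybenzene
Conditions: Ph3PCH3Br (1.5 equiv), KOtBu (1.5 equiv), THF, 0 °C to rt
Reagents that add atoms: methyltriphenylphosphonium bromide, C[P+](c1ccccc1)(c1ccccc1)c1ccccc1.[Br-]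
Why: Wittig methylenation of the only carbonyl group, with the diaryl ether, aryl bromide and methyl ethers unaffected.

Step 5
Reactants: 8 1-bromo-5-{2-[4-(5-ethenyl-2,3-dimethoxyphenoxy)phenyl]ethyl}-2,3-dimethoxybenzene; 9 3-iodophenol
Product: 11 3-{2-[3-(4-{2-(3-bromo-4,5-dimethoxyphenyl)ethyl}phenoxy)-4,5-dimethoxyphenyl]ethyl}phenol, via B-alkyl-9-BBN borane 10 (not isolated)
Conditions: 9-BBN (1.3 equiv), THF, 0 °C to rt; then 9 (1.3 equiv), PdCl2(dppf) (5 mol%), 3 M aq K3PO4, DMF, 50 °C
Reagents that add atoms: none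
Why: The same hydroboration/B-alkyl Suzuki–Miyaura sequence as in step 2 installs ring D with its free meta-hydroxyl, again using the large rate gap between aryl iodide and hindered aryl bromide at palladium.

Step 6
Reactants: 11 3-{2-[3-(4-{2-(3-bromo-4,5-dimethoxyphenyl)ethyl}phenoxy)-4,5-dimethoxyphenyl]ethyl}phenol
Product: 12 tetra-O-methyl ether of the target (19-membered macrocycle; ring D oxygen now bonded to ring C at the former C–Br carbon)
Conditions: Pd(OAc)2 (10 mol%), tBuXPhos (15 mol%), K3PO4 (3 equiv), toluene, 100 °C, 11 added by syringe pump over 16 h (final 2 mM)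
Reagents that add atoms: none
Why: Proposed new method: palladium-catalysed intramolecular O-arylation used as a macrocyclisation to a diaryl ether cyclophane; zerovalent palladium carrying one bulky biaryl di-tert-butylphosphine adds oxidatively to the ortho-methoxy C–Br bond, the tethered ring D phenoxide displaces bromide at divalent palladium, and C–O reductive elimination (favoured by the ortho substituent and the bulky ligand) closes the strain-free 19-membered ring, with slow addition keeping free 11 dilute relative to catalyst so that cyclisation outruns oligomerisation; the closest known reaction types are the intermolecular palladium-catalysed diaryl ether synthesis with biaryl phosphine ligands and the copper-mediated Ullmann macrocyclisation.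

Step 7
Reactants: 12 tetra-O-methyl ether of the target
Product: 14 CNP0511668.0 (target tetraphenol), via bis(bromoborole) ester 13 (not isolated)
Conditions: BBr3 (10 equiv), CH2Cl2, −78 °C to rt; then H2O, 0 °C, under argon
Reagents that add atoms: none
Why: Lewis acid aryl methyl ether cleavage with BBr3 removes all four methyl groups through cyclic catechol bromoborates that hydrolyse on work-up, while the two diaryl ether bonds and the bibenzyl bridges are inert.

## Compound list

1 | 3-bromo-4,5-dimethoxybenzaldehyde | COc1cc(C=O)cc(Br)c1OC | starting material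
2 | 1-bromo-5-ethenyl-2,3-dimethoxybenzene | C=Cc1cc(Br)c(OC)c(OC)c1 | intermediate
3 | 4-iodophenol | Oc1ccc(I)cc1 | starting material
4 | 9-[2-(3-bromo-4,5-dimethoxyphenyl)ethyl]-9-borabicyclo[3.3.1]nonane | COc1cc(CCB2C3CCCC2CCC3)cc(Br)c1OC | intermediate (not isolated)
5 | 4-[2-(3-bromo-4,5-dimethoxyphenyl)ethyl]phenol | Oc1ccc(CCc2cc(Br)c(OC)c(OC)c2)cc1 | intermediate
6 | 3-iodo-4,5-dimethoxybenzaldehyde | COc1cc(C=O)cc(I)c1OC | starting material
7 | 3-{4-[2-(3-bromo-4,5-dimethoxyphenyl)ethyl]phenoxy}-4,5-dimethoxybenzaldehyde | O=Cc1cc(Oc2ccc(CCc3cc(Br)c(OC)c(OC)c3)cc2)c(OC)c(OC)c1 | intermediate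
8 | 1-bromo-5-{2-[4-(5-ethenyl-2,3-dimethoxyphenoxy)phenyl]ethyl}-2,3-dimethoxybenzene | C=Cc1cc(Oc2ccc(CCc3cc(Br)c(OC)c(OC)c3)cc2)c(OC)c(OC)c1 | intermediate
9 | 3-iodophenol | Oc1cccc(I)c1 | starting material
10 | 9-{2-[3-(4-{2-(3-bromo-4,5-dimethoxyphenyl)ethyl}phenoxy)-4,5-dimethoxyphenyl]ethyl}-9-borabicyclo[3.3.1]nonane | C1CCC2CCCC1B2CCc1cc(Oc2ccc(CCc3cc(Br)c(OC)c(OC)c3)cc2)c(OC)c(OC)c1 | intermediate (not isolated)
11 | 3-{2-[3-(4-{2-(3-bromo-4,5-dimethoxyphenyl)ethyl}phenoxy)-4,5-dimethoxyphenyl]ethyl}phenol | Oc1cccc(CCc2cc(Oc3ccc(CCc4cc(Br)c(OC)c(OC)c4)cc3)c(OC)c(OC)c2)c1 | intermediate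
12 | tetra-O-methyl ether of the target (macrocyclic bis(bibenzyl) with two diaryl ether bridges and four OMe groups) | COc1cc2cc(c1OC)Oc1ccc(cc1)CCc1cc(OC)c(OC)c(c1)Oc1cccc(c1)CC2 | intermediate
13 | macrocycle with both catechol units tied up as 2-bromo-1,3,2-benzodioxaboroles | BrB3Oc1cc2cc(c1O3)Oc1ccc(cc1)CCc1cc4OB(Br)Oc4c(c1)Oc1cccc(c1)CC2 | intermediate (not isolated)
14 | CNP0511668.0 (achiral macrocyclic tetraphenol) | Oc1cc2cc(c1O)Oc1ccc(cc1)CCc1cc(O)c(O)c(c1)Oc1cccc(c1)CC2 | target

## Step count and risks

Total steps: 7. Longest linear sequence: 7 (1 to 14; the route is fully linear).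

The three steps most likely to fail are steps 3, 5 and 6.

**Step 3.** The risk is incomplete iodide-over-bromide selectivity at copper, which would let phenol 5 condense with its own aryl bromide. The fallback reverses the polarity of the ether coupling so that the nucleophile carries no halide. It sets out from styrene 2: hydroboration with 9-BBN gives borane 4 as before, and B-alkyl Suzuki coupling with excess 1,4-diiodobenzene (PdCl2(dppf), aq K3PO4, DMF, 50 °C) gives 1-bromo-5-[2-(4-iodophenyl)ethyl]-2,3-dimethoxybenzene F1. Ullmann coupling of the unhindered aryl iodide of F1 with purchased 3-hydroxy-4,5-dimethoxybenzaldehyde (CuI, picolinic acid, K3PO4, DMSO, 80 °C) then comes back to the route at aldehyde 7.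

**Step 5.** The risk is loss of the ring C bromide or oligomerisation at palladium on this larger substrate, or sluggish coupling of the iodophenoxide. The fallback replaces steps 4 and 5 by olefination and a metal-free reduction. It sets out from aldehyde 7. 3-Hydroxybenzyl alcohol and PPh3·HBr in refluxing acetonitrile give (3-hydroxybenzyl)triphenylphosphonium bromide F2. Wittig reaction of F2 with 7 (KOtBu, 2.2 equiv per phosphonium, THF) gives the hydroxystilbene F3 as an E/Z mixture. Diimide reduction (TsNHNH2, NaOAc, DME/H2O, reflux) saturates the alkene without touching the aryl bromide and comes back to the route at bromo-phenol 11.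

**Step 6 (the proposed new step).** The risk is that reductive elimination from the large palladacycle is slow, giving hydrodebromination or oligomers. The fallback uses known chemistry and changes the bond-forming logic from aryl halide cross-coupling to oxidative arylboron coupling. It sets out from 11. Miyaura borylation (B2pin2, PdCl2(dppf), KOAc, dioxane, 90 °C) converts the aryl bromide into the pinacol boronate of 11, F4. Intramolecular Chan–Lam etherification of F4 (Cu(OAc)2, B(OH)3, pyridine, 4 Å sieves, MeCN, air, 60 °C, 2 mM) comes back to the route at macrocycle 12.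

## Further compounds

F1 | step 3 | 1-bromo-5-[2-(4-iodophenyl)ethyl]-2,3-dimethoxybenzene | COc1cc(CCc2ccc(I)cc2)cc(Br)c1OC
F2 | step 5 | (3-hydroxybenzyl)triphenylphosphonium bromide | Oc1cccc(C[P+](c2ccccc2)(c2ccccc2)c2ccccc2)c1.[Br-]
F3 | step 5 | 3-{2-[3-(4-{2-(3-bromo-4,5-dimethoxyphenyl)ethyl}phenoxy)-4,5-dimethoxyphenyl]ethenyl}phenol (E/Z mixture, no defined alkene geometry) | Oc1cccc(C=Cc2cc(Oc3ccc(CCc4cc(Br)c(OC)c(OC)c4)cc3)c(OC)c(OC)c2)c1
F4 | step 6 | 3-{2-[3-(4-{2-[3,4-dimethoxy-5-(4,4,5,5-tetramethyl-1,3,2-dioxaborolan-2-yl)phenyl]ethyl}phenoxy)-4,5-dimethoxyphenyl]ethyl}phenol | Oc1cccc(CCc2cc(Oc3ccc(CCc4cc(B5OC(C)(C)C(C)(C)O5)c(OC)c(OC)c4)cc3)c(OC)c(OC)c2)c1
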